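**Retrosynthetic overview**
1. Aryl–C1 bond (made last): B-alkyl Suzuki–Miyaura coupling of the hydroborated terminal alkene of an (8Z,11S)-dienol with unprotected 5-bromoresorcinol.
2. C6–C7 bond: the Z-homoallylic alcohol is the ring-opened form of (S)-2-hexyl-3,6-dihydro-2H-pyran. Its allylic C–O bond is exchanged for C–C with a hex-5-enyl Grignard reagent under nickel catalysis, so the cis ring olefin becomes Z-C8=C9.
3. C10–C11 and O–C7 bonds (made first): organocatalytic asymmetric oxa-Diels–Alder reaction of heptanal with buta-1,3-diene sets C11, the only stereocentre.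
4. Ring order: one ring only, the dihydropyran, formed in step 1 and opened in step 2; the arene is bought. No protecting groups.

Target check: 5-[(8Z,11S)-11-hydroxyheptadec-8-en-1-yl]benzene-1,3-diol. At C11 the priorities are OH > C10 (allylic CH2) > C12 (hexyl) > H, which gives S for the SMILES as written.

Assumption: the sense of induction of each chiral Brønsted acid is assigned by analogy with its closest reported reactions; if a first run gives the (R) series, the mirror-image acid is used and nothing else changes.

**Step 1**
Reactants: 1 heptanal; 2 buta-1,3-diene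
Product: 3 (S)-2-hexyl-3,6-dihydro-2H-pyran
Conditions: (S,S)-IDPi (BINOL-derived imidodiphosphorimidate, N-triflyl core, 3,3'-bis[3,5-bis(trifluoromethyl)phenyl] wings; 5 mol%), 2 (10 equiv, condensed), methylcyclohexane, −20 °C, sealed vessel, 72 h, freshly distilled 1 added over 24 h
Reagents that add atoms: none
Why: Proposed new method: a catalytic asymmetric oxa-Diels–Alder (hetero-Diels–Alder) reaction of the parent, unsubstituted diene with a linear enolisable aldehyde. The confined, very acidic IDPi protonates heptanal inside its chiral pocket, and s-cis butadiene adds through a strongly asynchronous [4+2] transition state (C–C bond first, allyl-cation character paired with the chiral anion, then C–O closure). Only the s-cis conformer can close the six-membered ring, so the olefin is necessarily cis, and the pocket lets only one aldehyde face react, which sets C11 as S. The closest known reaction is the IDPi-catalysed oxa-Diels–Alder reaction of aldehydes with 2-substituted dienes of the isoprene type; butadiene is roughly a hundred times less nucleophilic and lacks the cation-stabilising 2-substituent, which is offset by the large excess of diene, the higher temperature and slow aldehyde addition to hold back trioxane, aldol and Prins products.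

**Step 2**
Reactants: 3 (S)-2-hexyl-3,6-dihydro-2H-pyran; 4 6-bromohex-1-ene
Product: 7 (8Z,11S)-heptadeca-1,8-dien-11-ol, via hex-5-en-1-ylmagnesium bromide 5 (not isolated), via magnesium alkoxide 6 (not isolated)
Conditions: 4 (2.0 equiv), Mg turnings, THF, rt; then 3, NiCl2(dppp) (5 mol%), THF–toluene, 0 → 60 °C; 1 M HCl work-up
Reagents that add atoms: none
Why: Nickel-catalysed Kumada-type cross-coupling at the allylic C–O bond (Felkin-type Grignard ring opening of 3,6-dihydro-2H-pyrans to cis-homoallylic alcohols). Magnesium-assisted oxidative addition of zerovalent nickel to O1–C6 gives a ring-derived anti allyl–nickel alkoxide, and the chelating diphosphine favours C–C reductive elimination at the unhindered CH2 terminus over β-hydride loss, so the ring cis geometry becomes the Z olefin and the non-allylic C11 stereocentre is untouched.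

**Step 3**
Reactants: 7 (8Z,11S)-heptadeca-1,8-dien-11-ol; 8 5-bromobenzene-1,3-diol
Product: 10 5-[(8Z,11S)-11-hydroxyheptadec-8-en-1-yl]benzene-1,3-diol, via diboron adduct 9 (not isolated)
Conditions: 9-BBN (2.1 equiv B–H), THF, 0 °C → rt, 3 h; then 8 (1.2 equiv), Pd(OAc)2 (5 mol%), SPhos (10 mol%), degassed aq K3PO4 (6 equiv), THF–H2O, 60 °C, 12 h; work-up at pH 5
Reagents that add atoms: none
Why: Anti-Markovnikov hydroboration with 9-BBN followed by B-alkyl Suzuki–Miyaura coupling. The terminal alkene reacts far faster than the internal cis alkene, the alcohol is masked in the flask as its borinate, and the electron-rich phosphine couples the aryl bromide even as its bis-phenoxide under excess base, so neither C11 nor the Z olefin is touched.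

**Compound list**
1 | heptanal | CCCCCCC=O | starting material
2 | buta-1,3-diene | C=CC=C | starting material
3 | (S)-2-hexyl-3,6-dihydro-2H-pyran | CCCCCC[C@H]1CC=CCO1 | intermediate
4 | 6-bromohex-1-ene | C=CCCCCBr | starting material
5 | hex-5-en-1-ylmagnesium bromide | C=CCCCC[Mg]Br | intermediate
6 | bromomagnesium (8Z,11S)-heptadeca-1,8-dien-11-olate | CCCCCC[C@H](O[Mg]Br)C/C=C\CCCCCC=C | intermediate
7 | (8Z,11S)-heptadeca-1,8-dien-11-ol | CCCCCC[C@H](O)C/C=C\CCCCCC=C | intermediate
8 | 5-bromobenzene-1,3-diol | Oc1cc(O)cc(Br)c1 | starting material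
9 | 9-{[(8Z,11S)-1-(9-borabicyclo[3.3.1]nonan-9-yl)heptadec-8-en-11-yl]oxy}-9-borabicyclo[3.3.1]nonane | CCCCCC[C@H](OB1C2CCCC1CCC2)C/C=C\CCCCCCCB1C2CCCC1CCC2 | intermediate
10 | 5-[(8Z,11S)-11-hydroxyheptadec-8-en-1-yl]benzene-1,3-diol | CCCCCC[C@H](O)C/C=C\CCCCCCCc1cc(O)cc(O)c1 | target

**Totals**
Total step count: 3. Longest linear sequence: 3 (1 → 3 → 7 → 10).

**Steps most likely to fail, most risky first**

Step 1 (the proposed new reaction). Butadiene may be too weak a nucleophile, so conversion stalls, Prins or trioxane products dominate, or the ee is low. The fallback uses known chemistry only; it sets out from 1 and comes back at 3. Heptanal 1 is allylated with allylboronic acid pinacol ester under (R)-TRIP ((R)-3,3'-bis(2,4,6-triisopropylphenyl)-1,1'-binaphthyl-2,2'-diyl hydrogen phosphate, 5 mol%, toluene, −30 °C; chiral phosphoric acid-catalysed allylboration) to give (S)-dec-1-en-4-ol F1. O-Allylation (NaH, allyl bromide, THF–DMF, 0 °C → rt) gives (S)-4-(prop-2-en-1-yloxy)dec-1-ene F2. Ring-closing metathesis with the second-generation Grubbs catalyst RuCl2(H2IMes)(PCy3)(=CHPh) (2 mol%, CH2Cl2, 40 °C) then closes the dihydropyran 3 with loss of ethene. The stereocentre is still set by organocatalysis; the cost is two extra steps.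

Step 2. The risks are coupling at the substituted allyl terminus (branched vinyl isomer), reduction through β-hydride transfer, or Z → E leakage through allyl isomerisation. The fallback abandons the ring-opening logic; it sets out from 1 and comes back at 7, bypassing 3. 7-Bromohept-1-ene and Mg in THF give hept-6-en-1-ylmagnesium bromide F3, which is added to 2-(dichloromethyl)-4,4,5,5-tetramethyl-1,3,2-dioxaborolane (−78 °C → rt) to give rac-2-(1-chlorooct-7-en-1-yl)-4,4,5,5-tetramethyl-1,3,2-dioxaborolane F4. Vinylmagnesium bromide in the same flask (Matteson homologation) converts F4 into rac-2-(deca-1,9-dien-3-yl)-4,4,5,5-tetramethyl-1,3,2-dioxaborolane F5. F5 (2.2 equiv) and 1 with (R)-TRIP (5 mol%, toluene, −40 °C) give 7 directly by kinetic-resolution allylboration: the matched boronate enantiomer reacts through a chair with its α-alkyl group axial, which delivers the Z olefin and C11 in one event.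

Step 3. The risks are sluggish oxidative addition or catalyst inhibition by the free resorcinol, or partial hydroboration of the internal alkene. The fallback replaces the protecting-group-free coupling by a protected-phenol sequence; it sets out from 7 and 8 and comes back at 10. 8 is silylated (TBSCl, imidazole, DMF, rt) to 1-bromo-3,5-bis[(tert-butyldimethylsilyl)oxy]benzene F6. Adduct 9, made from 7 as in step 3, is coupled with F6 (Pd(OAc)2, SPhos, aq K3PO4, THF, 60 °C) to (8Z,11S)-1-{3,5-bis[(tert-butyldimethylsilyl)oxy]phenyl}heptadec-8-en-11-ol F7. TBAF (THF, 0 °C) then releases 10.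

**Further compounds**
F1 | step 1 | (S)-dec-1-en-4-ol | CCCCCC[C@H](O)CC=C
F2 | step 1 | (S)-4-(prop-2-en-1-yloxy)dec-1-ene | CCCCCC[C@H](OCC=C)CC=C
F3 | step 2 | hept-6-en-1-ylmagnesium bromide | C=CCCCCC[Mg]Br
F4 | step 2 | rac-2-(1-chlorooct-7-en-1-yl)-4,4,5,5-tetramethyl-1,3,2-dioxaborolane | C=CCCCCCC(Cl)B1OC(C)(C)C(C)(C)O1
F5 | step 2 | rac-2-(deca-1,9-dien-3-yl)-4,4,5,5-tetramethyl-1,3,2-dioxaborolane | C=CCCCCCC(C=C)B1OC(C)(C)C(C)(C)O1
F6 | step 3 | 1-bromo-3,5-bis[(tert-butyldimethylsilyl)oxy]benzene | CC(C)(C)[Si](C)(C)Oc1cc(Br)cc(O[Si](C)(C)C(C)(C)C)c1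
F7 | step 3 | (8Z,11S)-1-{3,5-bis[(tert-butyldimethylsilyl)oxy]phenyl}heptadec-8-en-11-ol | CCCCCC[C@H](O)C/C=C\CCCCCCCc1cc(O[Si](C)(C)C(C)(C)C)cc(O[Si](C)(C)C(C)(C)C)c1
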